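Retrosynthetic cuts, in order: the ester C–O bond (linoleoyl chloride + C20 dienol); the C7–C8 bond of the nonadienyl chain (alkyl–alkenyl Suzuki–Miyaura coupling); the C1–C2 bond of the 2,6,6-trimethylcyclohex-2-en-1-yl ring.
Forward: an open-chain racemic vinyl carbinol carrying an alkenyltrifluoroborate (boron cis to the chain) is closed to the only ring, a 6-vinylcyclohexene; its vinyl group is hydroborated and joined to a C10 (E,E)-iodo dienol; acylation ends the route.
Feature used: ring C1 (the stereocentre) lies between alkene carbon C2 (of C2=C3) and quaternary C6 and bears chain carbons C9–C8; with C9–C8 as a vinyl group, C1 is the substituted end of an allyl unit and C2 the boron-bearing carbon of an alkenylborate.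
One ipso allylic alkenylation therefore closes the ring, keeps C2=C3 in place, leaves a vinyl handle for the chain, and cannot drift to a diene because C6 has no hydrogen.
Stereochemistry: C1 (S) from the chiral iridium catalyst acting on both enantiomers of the carbinol (enantioconvergent); 2E from an enol phosphate–cuprate substitution, 6E from syn-hydrozirconation, 9Z,12Z from the purchased acyl chloride.

Key step: step 5

Assumption: 1 is taken as purchasable (it is the Michael adduct of isobutyraldehyde and methyl acrylate), and the ligand antipode written in step 5 is the one assumed, by analogy with intermolecular cases, to give the S centre; its mirror image is used if the sense proves opposite.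

Step 1
Reactants: 1 methyl 4,4-dimethyl-5-oxopentanoate
Product: 3 6-ethenyl-5,5-dimethyloxan-2-one (racemic), via hydroxy ester 2 (not isolated)
Conditions: CH2=CHMgBr (1.05 equiv), THF, −78 → 0 °C; 1 M HCl; then PPTS (cat.), PhMe, 40 °C
Reagents that add atoms: vinylmagnesium bromide, C=C[Mg]Br
Why: Grignard 1,2-addition is much faster at the aldehyde than at the methyl ester at low temperature, and the δ-hydroxy ester should lactonise readily (gem-dimethyl effect); the carbinol centre is formed as a racemate, which is intended because step 5 is enantioconvergent.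

Step 2
Reactants: 3 6-ethenyl-5,5-dimethyloxan-2-one (racemic)
Product: 4 6-ethenyl-5,5-dimethyloxan-2-ol (racemic, anomeric mixture)
Conditions: i-Bu2AlH (1.1 equiv), CH2Cl2, −78 °C; aq. KNaC4H4O6 (potassium sodium tartrate)
Reagents that add atoms: none
Why: Partial reduction of a δ-lactone by i-Bu2AlH at −78 °C stops at the aluminium hemiacetal and should give the lactol on work-up (lactone-to-lactol reduction), the anomeric centre being of no consequence.

Step 3
Reactants: 4 6-ethenyl-5,5-dimethyloxan-2-ol
Product: 6 (7Z)-8-iodo-4,4-dimethylnona-1,7-dien-3-ol (racemic), via hydroxy aldehyde 5 (not isolated)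
Conditions: EtPPh3I, n-BuLi, THF, 0 °C; I2, −78 °C; NaN(SiMe3)2, −78 → −20 °C; then 4 (as its sodium salt, NaN(SiMe3)2), −78 °C → rt; ylide in excess
Reagents that add atoms: ethyltriphenylphosphonium iodide, CC[P+](c1ccccc1)(c1ccccc1)c1ccccc1.[I-]; iodine, II
Why: Wittig olefination of the ring-opened lactol with the α-iodo ylide (Stork–Zhao-type iodo-olefination) is kinetically Z-selective for 2-iodoalk-2-enes, which places iodine cis to the chain as the later ring closure requires.

Step 4
Reactants: 6 (7Z)-8-iodo-4,4-dimethylnona-1,7-dien-3-ol (racemic)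
Product: 8 potassium trifluoro[(2E)-7-hydroxy-6,6-dimethylnona-2,8-dien-2-yl]borate (racemic; boron cis to the chain), via pinacol boronate 7 (not isolated)
Conditions: B2pin2, PdCl2(PPh3)2 (cat.), PPh3, KOPh, PhMe, 50 °C; filtration; then aq. KHF2, MeOH, rt; crystallisation from acetone/Et2O
Reagents that add atoms: bis(pinacolato)diboron, CC1(C)OB(OC1(C)C)B1OC(C)(C)C(C)(C)O1; potassium hydrogen difluoride, [K+].F[H-]F
Why: Miyaura borylation of alkenyl iodides proceeds with retention of alkene geometry under the mild phenoxide conditions that tolerate a free alcohol, and KHF2 should convert the boronate into the crystalline, air-stable trifluoroborate.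

Step 5
Reactants: 8 potassium trifluoro[(2E)-7-hydroxy-6,6-dimethylnona-2,8-dien-2-yl]borate (racemic)
Product: 9 (6S)-6-ethenyl-1,5,5-trimethylcyclohex-1-ene
Conditions: [Ir(cod)Cl]2 (4 mol %), (S)-L (16 mol %), n-Bu4NHSO4 (0.4 equiv), aq. HF (1.5 equiv), 1,4-dioxane (0.01 M), 25 °C, polypropylene flask; L = 5-(dinaphtho[2,1-d:1',2'-f][1,3,2]dioxaphosphepin-4-yl)-5H-dibenzo[b,f]azepine; pentane extraction, careful concentration (volatile product)
Reagents that add atoms: none
Why: Proposed new method: acid-assisted ionisation of the allylic C–O bond of either enantiomer of 8 at the monovalent iridium–(P,olefin) catalyst should give one preferred allyl complex of trivalent iridium (the diastereomeric complexes can equilibrate by π–σ–π isomerisation through the unsubstituted terminus), so the racemate is funnelled into one configuration; the tethered alkenyltrifluoroborate then attacks the substituted allyl terminus with its boron-bearing carbon, anti to the metal, and the β-borato cation loses BF3 to fluoride, restoring the double bond in its original place. The closest known reaction types are the intermolecular iridium-catalysed enantioconvergent allylic alkenylation of racemic branched allylic alcohols with potassium alkenyltrifluoroborates and the iridium-catalysed allyl-initiated polyene cyclisation with the same ligand class; the ring-closing, neopentylic case is what is new. The six-membered carbocycle closes 6-exo-trig at the allyl electrophile (the allyl C=C stays outside the ring as the vinyl group) and endocyclic with respect to the nucleophilic alkene, through a chair-like array in which the cis boron/chain geometry of 8 lets the C–B bond align with the developing empty orbital. The only new stereocentre, ring C1 (S), is controlled by the ligand-defined face of the allyl terminus and not by the substrate. The step needs branched over linear attack (secured by ring size, six against eight), ipso over β attack of the alkenylborate (secured by β-boron stabilisation, which the five-membered alternative would forfeit), cyclisation over intermolecular coupling (gem-dimethyl effect and high dilution) and no diene formation (the neighbouring quaternary carbon has no hydrogen).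

Step 6
Reactants: 10 methyl acetoacetate; 11 1-bromobut-2-yne
Product: 12 methyl 3-oxooct-6-ynoate
Conditions: NaH, THF, 0 °C; n-BuLi, 0 °C; then 11, 0 °C → rt; aq. HCl
Reagents that add atoms: none
Why: The acetoacetate dianion reacts at its more nucleophilic terminal carbon with the propargylic bromide by SN2 (dianion γ-alkylation of a β-keto ester).

Step 7
Reactants: 12 methyl 3-oxooct-6-ynoate
Product: 13 methyl (2Z)-3-[(diethoxyphosphoryl)oxy]oct-2-en-6-ynoate
Conditions: NaH, Et2O, 0 °C; ClP(O)(OEt)2
Reagents that add atoms: diethyl chlorophosphate, CCOP(=O)(Cl)OCC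
Why: O-phosphorylation of the chelated sodium enolate of a β-keto ester should give the (Z)-enol phosphate selectively (enolate O-phosphorylation).

Step 8
Reactants: 13 methyl (2Z)-3-[(diethoxyphosphoryl)oxy]oct-2-en-6-ynoate
Product: 14 methyl (2E)-3-methyloct-2-en-6-ynoate
Conditions: Me2CuLi (from CuI and MeLi), Et2O, −78 → −45 °C; aq. NH4Cl
Reagents that add atoms: lithium dimethylcuprate, [Li+].C[Cu-]C
Why: Conjugate addition–elimination of the cuprate on the β-phosphoryloxy enoate occurs with retention, so the methyl group ends up cis to the ester (the E-enoate), and the internal alkyne is inert to the cuprate at low temperature.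

Step 9
Reactants: 14 methyl (2E)-3-methyloct-2-en-6-ynoate
Product: 15 (2E)-3-methyloct-2-en-6-yn-1-ol
Conditions: i-Bu2AlH (2.3 equiv), CH2Cl2, −78 °C; aq. KNaC4H4O6 (potassium sodium tartrate)
Reagents that add atoms: none
Why: i-Bu2AlH reduces the conjugated ester 1,2-selectively to the allylic alcohol without touching the alkene geometry or the alkyne (ester reduction).

Step 10
Reactants: 15 (2E)-3-methyloct-2-en-6-yn-1-ol
Product: 17 (2E,6E)-7-iodo-3-methylocta-2,6-dien-1-ol, via alkenylzirconocene 16 (not isolated)
Conditions: Cp2Zr(H)Cl (3.2 equiv), THF, rt → 50 °C; then I2, THF, 0 °C (to persisting colour)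
Reagents that add atoms: iodine, II
Why: syn-Hydrozirconation of the methyl-capped alkyne, equilibrated by excess hydride at 50 °C, should put zirconium on the less hindered methyl-bearing carbon, and iodinolysis with retention gives the (E)-2-iodoalk-2-ene (Schwartz hydrozirconation–iodination), the first equivalent of hydride being consumed by the hydroxyl.

Step 11
Reactants: 9 (6S)-6-ethenyl-1,5,5-trimethylcyclohex-1-ene; 17 (2E,6E)-7-iodo-3-methylocta-2,6-dien-1-ol
Product: 19 (2E,6E)-3,7-dimethyl-9-[(1S)-2,6,6-trimethylcyclohex-2-en-1-yl]nona-2,6-dien-1-ol, via alkylborane 18 (not isolated)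
Conditions: 9-BBN, THF, 0 °C → rt; then 17, PdCl2(dppf) (cat.), AsPh3, Cs2CO3, DMF/THF/H2O, rt
Reagents that add atoms: none
Why: 9-BBN hydroborates only the monosubstituted vinyl group, at its terminal carbon, and the primary alkylborane couples with the alkenyl iodide with retention of the E geometry (B-alkyl Suzuki–Miyaura coupling), the stereocentre not being involved.

Step 12
Reactants: 19 (2E,6E)-3,7-dimethyl-9-[(1S)-2,6,6-trimethylcyclohex-2-en-1-yl]nona-2,6-dien-1-ol; 20 linoleoyl chloride
Product: 21 (2E,6E)-3,7-dimethyl-9-[(1S)-2,6,6-trimethylcyclohex-2-en-1-yl]nona-2,6-dien-1-yl (9Z,12Z)-octadeca-9,12-dienoate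
Conditions: pyridine, DMAP (cat.), CH2Cl2, 0 °C → rt
Reagents that add atoms: none
Why: Acylation of the primary allylic alcohol by the acid chloride under amine catalysis (nucleophilic acyl substitution) is mild enough to leave the skipped (Z,Z)-diene and all trisubstituted alkenes unisomerised.

Compound list
1 | methyl 4,4-dimethyl-5-oxopentanoate | COC(=O)CCC(C)(C)C=O | starting material
2 | methyl 5-hydroxy-4,4-dimethylhept-6-enoate (racemic, not isolated) | COC(=O)CCC(C)(C)C(O)C=C | intermediate
3 | 6-ethenyl-5,5-dimethyloxan-2-one (racemic) | O=C1CCC(C)(C)C(C=C)O1 | intermediate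
4 | 6-ethenyl-5,5-dimethyloxan-2-ol (racemic, anomeric mixture) | OC1CCC(C)(C)C(C=C)O1 | intermediate
5 | 5-hydroxy-4,4-dimethylhept-6-enal (racemic, open-chain form of 4, not isolated) | O=CCCC(C)(C)C(O)C=C | intermediate
6 | (7Z)-8-iodo-4,4-dimethylnona-1,7-dien-3-ol (racemic) | C=CC(O)C(C)(C)CC/C=C(/C)I | intermediate
7 | (7E)-4,4-dimethyl-8-(4,4,5,5-tetramethyl-1,3,2-dioxaborolan-2-yl)nona-1,7-dien-3-ol (racemic, boron cis to the chain, not isolated) | C=CC(O)C(C)(C)CC/C=C(/C)B1OC(C)(C)C(C)(C)O1 | intermediate
8 | potassium trifluoro[(2E)-7-hydroxy-6,6-dimethylnona-2,8-dien-2-yl]borate (racemic) | C=CC(O)C(C)(C)CC/C=C(/C)[B-](F)(F)F.[K+] | intermediate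
9 | (6S)-6-ethenyl-1,5,5-trimethylcyclohex-1-ene | C=C[C@@H]1C(C)=CCCC1(C)C | intermediate
10 | methyl acetoacetate (methyl 3-oxobutanoate) | COC(=O)CC(C)=O | starting material
11 | 1-bromobut-2-yne | CC#CCBr | starting material
12 | methyl 3-oxooct-6-ynoate | CC#CCCC(=O)CC(=O)OC | intermediate
13 | methyl (2Z)-3-[(diethoxyphosphoryl)oxy]oct-2-en-6-ynoate | CC#CCC/C(OP(=O)(OCC)OCC)=C/C(=O)OC | intermediate
14 | methyl (2E)-3-methyloct-2-en-6-ynoate | CC#CCC/C(C)=C/C(=O)OC | intermediate
15 | (2E)-3-methyloct-2-en-6-yn-1-ol | CC#CCC/C(C)=C/CO | intermediate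
16 | C7-zirconated (2E,6E)-3-methylocta-2,6-dien-1-ol as its Cp2Zr(Cl) alkoxide, each zirconium being Cp2Zr(Cl) (cyclopentadienyl ligands drawn σ-bonded, not isolated) | C/C(=C\CC/C(C)=C/CO[Zr](Cl)(C1C=CC=C1)C1C=CC=C1)[Zr](Cl)(C1C=CC=C1)C1C=CC=C1 | intermediate
17 | (2E,6E)-7-iodo-3-methylocta-2,6-dien-1-ol | C/C(I)=C\CC/C(C)=C/CO | intermediate
18 | 9-{2-[(1S)-2,6,6-trimethylcyclohex-2-en-1-yl]ethyl}-9-borabicyclo[3.3.1]nonane (not isolated) | C(C[C@@H]1C(C)=CCCC1(C)C)B1C2CCCC1CCC2 | intermediate
19 | (2E,6E)-3,7-dimethyl-9-[(1S)-2,6,6-trimethylcyclohex-2-en-1-yl]nona-2,6-dien-1-ol | OC/C=C(\C)CC/C=C(\C)CC[C@@H]1C(C)=CCCC1(C)C | intermediate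
20 | linoleoyl chloride ((9Z,12Z)-octadeca-9,12-dienoyl chloride) | CCCCC/C=C\C/C=C\CCCCCCCC(=O)Cl | starting material
21 | (2E,6E)-3,7-dimethyl-9-[(1S)-2,6,6-trimethylcyclohex-2-en-1-yl]nona-2,6-dien-1-yl (9Z,12Z)-octadeca-9,12-dienoate | CCCCC/C=C\C/C=C\CCCCCCCC(=O)OC/C=C(\C)CC/C=C(\C)CC[C@@H]1C(C)=CCCC1(C)C | target

Total step count: 12. Longest linear sequence: 7 steps (steps 1–5, 11, 12; the branch 6–10, 11, 12 is equally long).

Steps most likely to fail

Risk 1 (step 5). Ionisation of the neopentylic carbinol at iridium may be too slow, so that protodeboronation of the alkenylborate or intermolecular coupling takes over, or the facial control at the hindered allyl terminus may be insufficient. The fallback keeps the same ring bond but gives up asymmetric induction in favour of separation, using known chemistry only. It sets out from pinacol boronate 7, isolated this time. Acylation by ClCO2Me, pyridine and DMAP in CH2Cl2 should give the racemic allylic methyl carbonate F1. An intramolecular allyl–alkenyl Suzuki–Miyaura coupling of F1 under zerovalent palladium, Pd(PPh3)4 in THF at 60 °C at high dilution, the liberated methoxide acting as base, should close the ring to racemic 6-ethenyl-1,5,5-trimethylcyclohex-1-ene F2. Hydroboration of F2 by 9-BBN gives the racemic alkylborane F3, which is coupled in the same flask to 17 under the conditions of step 11 to give the racemic dienol F4. F4 is resolved by preparative chromatography on a chiral stationary phase. Its S enantiomer is 19, where the route is rejoined.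

Risk 2 (step 3). The lactol may open too slowly at the low temperature that the thermally fragile iodo ylide tolerates, so that ylide decomposition and loss of iodine outrun the olefination. The fallback performs the olefination on an open-chain, protected aldehyde and sets out from lactone 3. Aminolysis by MeNH(OMe)·HCl and AlMe3 in CH2Cl2 should give the hydroxy N-methoxy-N-methyl amide F5. Silylation by Et3SiOTf and 2,6-lutidine gives the triethylsilyl ether F6, and i-Bu2AlH at −78 °C the silyloxy aldehyde F7. The same iodo-olefination as in step 3 then gives the silyl-protected Z-configured iodide F8. PPTS in MeOH removes the silyl group from F8, and the route is rejoined at 6.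

Risk 3 (step 10). Regiochemical equilibration of the alkenylzirconium may stay incomplete (zirconium at C6 instead of C7), and the free allylic alkoxide may consume hydride or undergo side reactions. The fallback abandons the C10 iodide and grows the chain stepwise, so that both trisubstituted alkenes come from stereodefined enol derivatives of β-keto esters. It sets out from alkylborane 18 and methyl acetoacetate 10. Compound 10 is converted by aq. Me4NOH and Tf2O into the E-configured enol triflate F9. B-alkyl Suzuki–Miyaura coupling of 18 and F9, catalysed by PdCl2(dppf) in the presence of K3PO4, should give, by retention, the E-configured enoate F10. i-Bu2AlH gives the allylic alcohol F11 and CBr4/PPh3 the allylic bromide F12. γ-Alkylation of the dianion of 10 by F12 gives the β-keto ester F13, NaH/ClP(O)(OEt)2 the Z-configured enol phosphate F14, and Me2CuLi the 2E,6E-dienoate F15. Reduction of F15 by i-Bu2AlH rejoins the route at 19.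

Further compounds
F1 | step 5 | (7E)-4,4-dimethyl-8-(4,4,5,5-tetramethyl-1,3,2-dioxaborolan-2-yl)nona-1,7-dien-3-yl methyl carbonate (racemic) | C=CC(OC(=O)OC)C(C)(C)CC/C=C(/C)B1OC(C)(C)C(C)(C)O1
F2 | step 5 | 6-ethenyl-1,5,5-trimethylcyclohex-1-ene (racemic) | C=CC1C(C)=CCCC1(C)C
F3 | step 5 | 9-[2-(2,6,6-trimethylcyclohex-2-en-1-yl)ethyl]-9-borabicyclo[3.3.1]nonane (racemic, not isolated) | C(CC1C(C)=CCCC1(C)C)B1C2CCCC1CCC2
F4 | step 5 | (2E,6E)-3,7-dimethyl-9-(2,6,6-trimethylcyclohex-2-en-1-yl)nona-2,6-dien-1-ol (racemic) | OC/C=C(\C)CC/C=C(\C)CCC1C(C)=CCCC1(C)C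
F5 | step 3 | 5-hydroxy-N-methoxy-N,4,4-trimethylhept-6-enamide (racemic) | CON(C)C(=O)CCC(C)(C)C(O)C=C
F6 | step 3 | N-methoxy-N,4,4-trimethyl-5-[(triethylsilyl)oxy]hept-6-enamide (racemic) | CON(C)C(=O)CCC(C)(C)C(O[Si](CC)(CC)CC)C=C
F7 | step 3 | 4,4-dimethyl-5-[(triethylsilyl)oxy]hept-6-enal (racemic) | O=CCCC(C)(C)C(O[Si](CC)(CC)CC)C=C
F8 | step 3 | triethyl{[(7Z)-8-iodo-4,4-dimethylnona-1,7-dien-3-yl]oxy}silane (racemic) | C=CC(O[Si](CC)(CC)CC)C(C)(C)CC/C=C(/C)I
F9 | step 10 | methyl (2E)-3-{[(trifluoromethyl)sulfonyl]oxy}but-2-enoate | C/C(OS(=O)(=O)C(F)(F)F)=C\C(=O)OC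
F10 | step 10 | methyl (2E)-3-methyl-5-[(1S)-2,6,6-trimethylcyclohex-2-en-1-yl]pent-2-enoate | COC(=O)/C=C(\C)CC[C@@H]1C(C)=CCCC1(C)C
F11 | step 10 | (2E)-3-methyl-5-[(1S)-2,6,6-trimethylcyclohex-2-en-1-yl]pent-2-en-1-ol | OC/C=C(\C)CC[C@@H]1C(C)=CCCC1(C)C
F12 | step 10 | (6S)-6-[(3E)-5-bromo-3-methylpent-3-en-1-yl]-1,5,5-trimethylcyclohex-1-ene | BrC/C=C(\C)CC[C@@H]1C(C)=CCCC1(C)C
F13 | step 10 | methyl (6E)-7-methyl-3-oxo-9-[(1S)-2,6,6-trimethylcyclohex-2-en-1-yl]non-6-enoate | COC(=O)CC(=O)CC/C=C(\C)CC[C@@H]1C(C)=CCCC1(C)C
F14 | step 10 | methyl (2Z,6E)-3-[(diethoxyphosphoryl)oxy]-7-methyl-9-[(1S)-2,6,6-trimethylcyclohex-2-en-1-yl]nona-2,6-dienoate | COC(=O)/C=C(OP(=O)(OCC)OCC)/CC/C=C(\C)CC[C@@H]1C(C)=CCCC1(C)C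
F15 | step 10 | methyl (2E,6E)-3,7-dimethyl-9-[(1S)-2,6,6-trimethylcyclohex-2-en-1-yl]nona-2,6-dienoate | COC(=O)/C=C(\C)CC/C=C(\C)CC[C@@H]1C(C)=CCCC1(C)C
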